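Ring C is cut at the C3–O and C2–H bonds, leading back to an achiral flav-2-ene (2-aryl-4H-chromene). One reagent-controlled syn hydroboration of its C2=C3 enol ether, followed by stereoretentive oxidation, should install the C2 hydrogen and the C3 hydroxyl together and create both stereocentres at once. The step exploits the trans relationship of the C2 aryl group and the C3 hydroxyl on ring C, with C3 beta to O1. The precursor is flat and stereochemically blank, with silyl ethers on ring A and benzyl ethers on ring B, made in four steps from threefold-symmetric phloroglucinol. The gallates go onto O5 and O7 last.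

Key step: step 5

Remark: monoisopinocampheylborane made from (+)-α-pinene (IpcBH2, C[C@H]1[C@H](B)C[C@@H]2C[C@H]1C2(C)C) is assumed, by analogy with 1-arylcycloalkenes, to give the (2R,3S) series. The sense is to be confirmed in a pilot run by converting a sample into catechin and comparing the sign of rotation with natural (+)-catechin; the reagent from (−)-α-pinene would be used instead if the sense proved opposite.

Step 1
Reactants: 1 phloroglucinol; 2 acrylic acid
Product: 3 5,7-dihydroxychroman-2-one
Conditions: 1 (3 equiv), 2 (1 equiv), Amberlyst-15 (polystyrene–SO3H resin), toluene, reflux, azeotropic removal of water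
Reagents that add atoms: none
Why: Acid-catalysed Friedel–Crafts conjugate addition of the very nucleophilic arene to acrylic acid followed by lactonisation onto a flanking hydroxyl is a known entry to dihydrocoumarins of polyphenols; the threefold symmetry of 1 makes every carbon/oxygen pair equivalent, and the excess of 1 suppresses a second annulation.

Step 2
Reactants: 3 5,7-dihydroxychroman-2-one
Product: 4 5,7-bis(triisopropylsilyloxy)chroman-2-one
Conditions: TIPSOTf (2.3 equiv), 2,6-lutidine (4 equiv), CH2Cl2, 0 °C → rt
Reagents that add atoms: triisopropylsilyl trifluoromethanesulfonate, CC(C)[Si](OS(=O)(=O)C(F)(F)F)(C(C)C)C(C)C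
Why: Silylation of phenols with a silyl triflate and a hindered pyridine base that cannot open the aryl lactone is routine, and triisopropylsilyl aryl ethers should survive the amide base, the mildly basic coupling and the perborate oxidation yet be cleaved by fluoride beside benzyl ethers.

Step 3
Reactants: 4 5,7-bis(triisopropylsilyloxy)chroman-2-one
Product: 6 5,7-bis(triisopropylsilyloxy)-4H-chromen-2-yl diphenyl phosphate, via potassium lactone enolate 5 (not isolated)
Conditions: (PhO)2P(O)Cl (1.5 equiv), THF/DMPU, −78 °C; KN(SiMe3)2 (1.3 equiv) added slowly, −78 °C; work-up and filtration with Et3N-treated silica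
Reagents that add atoms: diphenyl chlorophosphate, O=P(Cl)(Oc1ccccc1)Oc1ccccc1
Why: Ketene acetal phosphate formation by O-phosphorylation of a lactone enolate is a standard transformation, and generating the enolate with the chlorophosphate already present at −78 °C should trap it before the aryl ester enolate fragments by E1cB to a ketene and a phenoxide.

Step 4
Reactants: 6 5,7-bis(triisopropylsilyloxy)-4H-chromen-2-yl diphenyl phosphate; 7 3,4-bis(benzyloxy)phenylboronic acid
Product: 8 2-[3,4-bis(benzyloxy)phenyl]-5,7-bis(triisopropylsilyloxy)-4H-chromene (achiral flav-2-ene)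
Conditions: Pd(PPh3)4 (5 mol %), K3PO4 (3 equiv), 1,4-dioxane/H2O (10:1), degassed, 70 °C; purification on Et3N-deactivated silica, used without delay
Reagents that add atoms: none
Why: Suzuki–Miyaura coupling of lactone-derived ketene acetal phosphates with arylboronic acids under zerovalent palladium catalysis is established, the C2–O phosphate bond undergoing oxidative addition like a vinyl triflate while the aryl silyl and benzyl ethers are inert to the mild base.

Step 5
Reactants: 8 2-[3,4-bis(benzyloxy)phenyl]-5,7-bis(triisopropylsilyloxy)-4H-chromene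
Product: 10 (2R,3S)-2-[3,4-bis(benzyloxy)phenyl]-5,7-bis(triisopropylsilyloxy)chroman-3-ol, via chroman-3-yl(isopinocampheyl)borane 9 (not isolated)
Conditions: IpcBH2 (from (+)-α-pinene, 1.3 equiv), THF, −25 °C, then 0 °C; NaBO3·4H2O, THF/H2O, 0 °C → rt
Reagents that add atoms: sodium perborate (source of the C3 oxygen), [Na+].[Na+].O[B-]1(O)OO[B-](O)(O)OO1
Why: Proposed new method: the B–H bond of the chiral monoalkylborane should add across the C2=C3 enol ether through a concerted four-centre transition state, boron bonding to C3 (the nucleophilic carbon beta to O1 and the one remote from the aryl group) and hydride to C2 on the same face, after which the C3–B bond is oxidised to C3–O with retention by 1,2-migration onto peroxoborate oxygen. The closest known reactions are the hydroboration–oxidation of flav-2-enes and other cyclic enol ethers with achiral boranes to trans-2-substituted 3-ols and the monoisopinocampheylborane hydroboration of 1-arylcycloalkenes to enantioenriched trans-2-arylcycloalkanols; the combination of the two on a 2-aryl-4H-chromene is what is new. No ring is closed in this step. C2 and C3 are created together: their trans relationship follows from suprafacial H/B addition plus retentive oxidation, and their absolute configuration is controlled by the isopinocampheyl group on boron, expected to lead to (2R,3S) because the reagent from (+)-α-pinene is known to convert 1-arylcycloalkenes such as 1-phenylcyclopentene into the spatially corresponding (1S,2R) trans-2-arylcycloalkanols. The step needs only enantioface selectivity, regiochemistry being fixed by the enol ether polarisation reinforced by the C2 aryl group and diastereoselectivity by the mechanism, and the flat trisubstituted alkene with a large aryl group at C2 and a hydrogen at C3 is the substitution pattern this reagent discriminates best. Ring-opening beta-elimination of the beta-aryloxy borane should be held back by the low temperature, the gauche B–C3–C2–O1 geometry, the poor leaving ability of the electron-rich aryloxide and the immediate mild oxidation, and the enantiomeric purity can be raised by recrystallising 11.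

Step 6
Reactants: 10 (2R,3S)-2-[3,4-bis(benzyloxy)phenyl]-5,7-bis(triisopropylsilyloxy)chroman-3-ol
Product: 11 3',4'-di-O-benzyl-(+)-catechin [(2R,3S)-2-[3,4-bis(benzyloxy)phenyl]chroman-3,5,7-triol]
Conditions: Bu4NF (2.2 equiv), AcOH (2.2 equiv), THF, 0 °C, under argon
Reagents that add atoms: none
Why: Fluoride-induced desilylation of aryl silyl ethers is fast and selective, and the acetic acid buffer protonates the electron-rich phenoxides at once, so the benzyl ethers, the secondary alcohol and both stereocentres should be untouched and air oxidation of ring A limited.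

Step 7
Reactants: 12 3,4,5-tris(benzyloxy)benzoic acid
Product: 13 3,4,5-tris(benzyloxy)benzoyl chloride
Conditions: (COCl)2 (1.5 equiv), N,N-dimethylformamide (cat.), CH2Cl2, 0 °C → rt; evaporated and used crude
Reagents that add atoms: oxalyl chloride, O=C(Cl)C(=O)Cl
Why: Acid chloride formation with oxalyl chloride under formamide catalysis (chloroiminium activation) is standard and is tolerated by benzyl aryl ethers.

Step 8
Reactants: 11 3',4'-di-O-benzyl-(+)-catechin; 13 3,4,5-tris(benzyloxy)benzoyl chloride
Product: 14 (2R,3S)-3',4'-di-O-benzyl-(+)-catechin 5,7-bis(3,4,5-tri-O-benzylgallate) with free 3-hydroxyl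
Conditions: 13 (2.1 equiv), Et3N (2.5 equiv), CH2Cl2/THF, −20 → 0 °C, no acyl-transfer catalyst
Reagents that add atoms: none
Why: Amine-mediated esterification with an acid chloride is chemoselective for the two acidic phenols, which react through their ammonium phenoxides much faster than the neutral, hindered secondary C3 hydroxyl when no acyl-transfer catalyst is present and the acid chloride is limited to about two equivalents.

Step 9
Reactants: 14 (2R,3S)-3',4'-di-O-benzyl-(+)-catechin 5,7-bis(3,4,5-tri-O-benzylgallate)
Product: 15 catechin 5,7-di-O-gallate, (2R,3S)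
Conditions: H2 (1 atm), Pd(OH)2/C, THF/EtOAc, rt; filtration under argon, lyophilisation
Reagents that add atoms: none
Why: Catalytic hydrogenolysis of benzyl aryl ethers in a neutral, non-nucleophilic medium should release all eight phenols, while the aryl gallate esters (no alcohol or base present to cause transesterification or acyl migration), the C2–O1 bond of ring C and the two stereocentres are expected to survive as they do in flavan-3-ol chemistry generally.

Compound list
1 | phloroglucinol | Oc1cc(O)cc(O)c1 | starting material
2 | acrylic acid | C=CC(=O)O | starting material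
3 | 5,7-dihydroxychroman-2-one | O=C1CCc2c(O)cc(O)cc2O1 | intermediate
4 | 5,7-bis(triisopropylsilyloxy)chroman-2-one | O=C1CCc2c(O[Si](C(C)C)(C(C)C)C(C)C)cc(O[Si](C(C)C)(C(C)C)C(C)C)cc2O1 | intermediate
5 | potassium 5,7-bis(triisopropylsilyloxy)-4H-chromen-2-olate (lactone enolate, not isolated) | [K+].[O-]C1=CCc2c(O[Si](C(C)C)(C(C)C)C(C)C)cc(O[Si](C(C)C)(C(C)C)C(C)C)cc2O1 | intermediate
6 | 5,7-bis(triisopropylsilyloxy)-4H-chromen-2-yl diphenyl phosphate | O=P(Oc1ccccc1)(Oc1ccccc1)OC1=CCc2c(O[Si](C(C)C)(C(C)C)C(C)C)cc(O[Si](C(C)C)(C(C)C)C(C)C)cc2O1 | intermediate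
7 | 3,4-bis(benzyloxy)phenylboronic acid | OB(O)c1ccc(OCc2ccccc2)c(OCc2ccccc2)c1 | starting material
8 | 2-[3,4-bis(benzyloxy)phenyl]-5,7-bis(triisopropylsilyloxy)-4H-chromene | C1(c2ccc(OCc3ccccc3)c(OCc3ccccc3)c2)=CCc2c(O[Si](C(C)C)(C(C)C)C(C)C)cc(O[Si](C(C)C)(C(C)C)C(C)C)cc2O1 | intermediate
9 | [(2S,3S)-2-[3,4-bis(benzyloxy)phenyl]-5,7-bis(triisopropylsilyloxy)chroman-3-yl](isopinocampheyl)borane, 2,3-trans, same spatial arrangement as 10 (the C2 descriptor differs only because boron ranks below carbon; not isolated) | CC(C)[Si](C(C)C)(C(C)C)Oc1cc(O[Si](C(C)C)(C(C)C)C(C)C)c2c(c1)O[C@H](c1ccc(OCc3ccccc3)c(OCc3ccccc3)c1)[C@@H](B[C@@H]1C[C@@H]3C[C@H]([C@H]1C)C3(C)C)C2 | intermediate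
10 | (2R,3S)-2-[3,4-bis(benzyloxy)phenyl]-5,7-bis(triisopropylsilyloxy)chroman-3-ol | CC(C)[Si](C(C)C)(C(C)C)Oc1cc(O[Si](C(C)C)(C(C)C)C(C)C)c2c(c1)O[C@H](c1ccc(OCc3ccccc3)c(OCc3ccccc3)c1)[C@@H](O)C2 | intermediate
11 | 3',4'-di-O-benzyl-(+)-catechin, (2R,3S) | Oc1cc(O)c2c(c1)O[C@H](c1ccc(OCc3ccccc3)c(OCc3ccccc3)c1)[C@@H](O)C2 | intermediate
12 | 3,4,5-tris(benzyloxy)benzoic acid | O=C(O)c1cc(OCc2ccccc2)c(OCc2ccccc2)c(OCc2ccccc2)c1 | starting material
13 | 3,4,5-tris(benzyloxy)benzoyl chloride | O=C(Cl)c1cc(OCc2ccccc2)c(OCc2ccccc2)c(OCc2ccccc2)c1 | intermediate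
14 | 3',4'-di-O-benzyl-(+)-catechin 5,7-bis(3,4,5-tri-O-benzylgallate), (2R,3S) | O=C(Oc1cc(OC(=O)c2cc(OCc3ccccc3)c(OCc3ccccc3)c(OCc3ccccc3)c2)c2c(c1)O[C@H](c1ccc(OCc3ccccc3)c(OCc3ccccc3)c1)[C@@H](O)C2)c1cc(OCc2ccccc2)c(OCc2ccccc2)c(OCc2ccccc2)c1 | intermediate
15 | catechin 5,7-di-O-gallate, (2R,3S) | O=C(Oc1cc(OC(=O)c2cc(O)c(O)c(O)c2)c2c(c1)O[C@H](c1ccc(O)c(O)c1)[C@@H](O)C2)c1cc(O)c(O)c(O)c1 | target

Total step count: 9. Longest linear sequence: 8 steps (steps 1 to 6, then 8 and 9); step 7 is a one-step side branch.

Steps most likely to fail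

Step 5. The isopinocampheyl group may discriminate the two faces of the C2=C3 bond poorly, or the hindered reagent may add so slowly that ring-opening elimination of the beta-aryloxy borane competes. The fallback gives up asymmetric induction for resolution and uses only known chemistry. Setting out from 8, hydroboration with BH3·SMe2 in THF at 0 °C and oxidation with NaBO3·4H2O, a sequence precedented for flav-2-enes, should give the racemic 2,3-trans alcohol F1. Its enantiomers are then separated by preparative chromatography on an amylose tris(3,5-dimethylphenylcarbamate) stationary phase. The (2R,3S) enantiomer is 10, where the route is rejoined, its identity being checked by the rotation sign after conversion of a sample into catechin.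

Step 3. The aryl ester enolate may fragment to a ketene and a phenoxide before it is phosphorylated, or the ketene acetal phosphate may hydrolyse during isolation. The fallback abandons the cross-coupling and forms the C2–aryl bond by carbonyl addition. Setting out from 4, aminolysis with MeNHOMe·HCl and iPrMgCl in THF at −20 °C should open the lactone to the N-methoxy-N-methylamide F2. Addition of 3,4-bis(benzyloxy)phenylmagnesium bromide F3 in a Weinreb ketone synthesis should then give the 2-hydroxyaryl ketone F4, which exists in equilibrium with its cyclic hemiketal. F3 is prepared from commercial 4-bromo-1,2-bis(benzyloxy)benzene and magnesium turnings and used at 2.5 equiv, the first equivalent being consumed by the phenol. Cyclodehydration with catalytic pyridinium p-toluenesulfonate in toluene with azeotropic removal of water closes ring C and comes back to the route at 8, bypassing 6 and step 4.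

Step 8. Acylation may spill over to the secondary C3 hydroxyl, or stall at the mono-ester because the 5-hydroxyl peri to C4 reacts more slowly, giving mixtures that are hard to separate. The fallback removes the selectivity question with one more protecting group. Setting out from 10, benzylation of the C3 hydroxyl (NaH, BnBr, Bu4NI, THF, 0 °C to rt) should give the 3-O-benzyl ether F5. Desilylation as in step 6 gives the 5,7-diphenol F6. Exhaustive acylation with excess 13, Et3N and catalytic 4-(dimethylamino)pyridine gives the nonabenzyl bis-gallate F7. Hydrogenolysis as in step 9 removes all nine benzyl groups and comes back to the route at 15.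

Further compounds
F1 | step 5 | racemic trans-2-[3,4-bis(benzyloxy)phenyl]-5,7-bis(triisopropylsilyloxy)chroman-3-ol, (2R,3S) and (2S,3R) enantiomers | CC(C)[Si](C(C)C)(C(C)C)Oc1cc(O[Si](C(C)C)(C(C)C)C(C)C)c2c(c1)O[C@H](c1ccc(OCc3ccccc3)c(OCc3ccccc3)c1)[C@@H](O)C2.CC(C)[Si](C(C)C)(C(C)C)Oc1cc(O[Si](C(C)C)(C(C)C)C(C)C)c2c(c1)O[C@@H](c1ccc(OCc3ccccc3)c(OCc3ccccc3)c1)[C@H](O)C2
F2 | step 3 | 3-[2-hydroxy-4,6-bis(triisopropylsilyloxy)phenyl]-N-methoxy-N-methylpropanamide | CON(C)C(=O)CCc1c(O)cc(O[Si](C(C)C)(C(C)C)C(C)C)cc1O[Si](C(C)C)(C(C)C)C(C)C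
F3 | step 3 | 3,4-bis(benzyloxy)phenylmagnesium bromide | Br[Mg]c1ccc(OCc2ccccc2)c(OCc2ccccc2)c1
F4 | step 3 | 1-[3,4-bis(benzyloxy)phenyl]-3-[2-hydroxy-4,6-bis(triisopropylsilyloxy)phenyl]propan-1-one | O=C(CCc1c(O)cc(O[Si](C(C)C)(C(C)C)C(C)C)cc1O[Si](C(C)C)(C(C)C)C(C)C)c1ccc(OCc2ccccc2)c(OCc2ccccc2)c1
F5 | step 8 | (2R,3S)-3-(benzyloxy)-2-[3,4-bis(benzyloxy)phenyl]-5,7-bis(triisopropylsilyloxy)chroman | CC(C)[Si](C(C)C)(C(C)C)Oc1cc(O[Si](C(C)C)(C(C)C)C(C)C)c2c(c1)O[C@H](c1ccc(OCc3ccccc3)c(OCc3ccccc3)c1)[C@@H](OCc1ccccc1)C2
F6 | step 8 | 3,3',4'-tri-O-benzyl-(+)-catechin, (2R,3S) | Oc1cc(O)c2c(c1)O[C@H](c1ccc(OCc3ccccc3)c(OCc3ccccc3)c1)[C@@H](OCc1ccccc1)C2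
F7 | step 8 | 3,3',4'-tri-O-benzyl-(+)-catechin 5,7-bis(3,4,5-tri-O-benzylgallate), (2R,3S) | O=C(Oc1cc(OC(=O)c2cc(OCc3ccccc3)c(OCc3ccccc3)c(OCc3ccccc3)c2)c2c(c1)O[C@H](c1ccc(OCc3ccccc3)c(OCc3ccccc3)c1)[C@@H](OCc1ccccc1)C2)c1cc(OCc2ccccc2)c(OCc2ccccc2)c(OCc2ccccc2)c1
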